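**Strategy.** Ring E carries the ring D oxygen at E1, the ring F oxygen at E4, hydroxyls at E3 and E5 and hydrogens at E2 and E6. This pattern maps onto a cyclised 3‑aryloxy‑5‑oxo‑6‑aryloxyhex‑2‑enoate, so ring E is built from acyclic carbon rather than by aryl–oxygen coupling. In one operation the lithium dienolate of a methyl (E)‑3‑aryloxybut‑2‑enoate bearing rings A–D is acylated by an aryloxyacetic Weinreb amide bearing rings F–G, and the keto ester closes by Claisen condensation and aromatises (bonds E5–E6 and E3–E4). The precursors come from repeated Ullmann coupling/Baeyer–Villiger oxidation with formyl‑activated aryl bromides and from C–H borylation/oxidation. BBr3 then frees all phenols.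

Key step: step 12

Remark: rings are lettered A to G from the 2,4,6‑trioxygenated end, E1 is the ring E carbon bonded to the ring D oxygen and E4 the one bonded to the ring F oxygen; compounds 1, 2, 9, 14, 16 and 20 are taken as catalogue compounds. "ABCD‑aryloxy" means the aryloxy group of phenol 13 and "FG‑aryloxy" that of phenol 19.

**Step 1**
Reactants: 1 2,4,6-trimethoxyphenol; 2 4-bromo-2,6-dimethoxybenzaldehyde
Product: 3 2,6-dimethoxy-4-(2,4,6-trimethoxyphenoxy)benzaldehyde (AB aldehyde)
Conditions: CuI (10 mol%), picolinic acid (20 mol%), K3PO4 (2 equiv), DMSO, 90 °C, argon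
Reagents that add atoms: none
Why: Ullmann diaryl ether synthesis, in which the CuI/picolinate catalyst accepts di-ortho-substituted phenoxides and the unhindered bromide of 2 is activated by its para formyl group.

**Step 2**
Reactants: 3 AB aldehyde
Product: 5 2,6-dimethoxy-4-(2,4,6-trimethoxyphenoxy)phenol (AB phenol), via AB formate 4 (not isolated)
Conditions: mCPBA (1.2 equiv), CH2Cl2, 0 °C to rt; aqueous NaHCO3 wash; then K2CO3 (cat.), MeOH, rt
Reagents that add atoms: mCPBA, OOC(=O)c1cccc(Cl)c1
Why: Baeyer–Villiger (Dakin-type) oxidation, in which the 2,4,6-trioxygenated aryl group migrates in preference to hydride and the resulting aryl formate is transesterified by methanol.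

**Step 3**
Reactants: 5 AB phenol; 2 4-bromo-2,6-dimethoxybenzaldehyde
Product: 6 4-[2,6-dimethoxy-4-(2,4,6-trimethoxyphenoxy)phenoxy]-2,6-dimethoxybenzaldehyde (ABC aldehyde)
Conditions: CuI (10 mol%), picolinic acid (20 mol%), K3PO4 (2 equiv), DMSO, 90 °C, argon
Reagents that add atoms: none
Why: Ullmann diaryl ether synthesis of the same kind as step 1, since 5 is again a 2,6-dimethoxyphenol and the bromide is the same activated partner.

**Step 4**
Reactants: 6 ABC aldehyde
Product: 8 4-[2,6-dimethoxy-4-(2,4,6-trimethoxyphenoxy)phenoxy]-2,6-dimethoxyphenol (ABC phenol), via ABC formate 7 (not isolated)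
Conditions: mCPBA (1.2 equiv), CH2Cl2, 0 °C to rt; aqueous NaHCO3 wash; then K2CO3 (cat.), MeOH, rt
Reagents that add atoms: mCPBA, OOC(=O)c1cccc(Cl)c1
Why: Baeyer–Villiger oxidation of an electron-rich 2,4,6-trioxygenated benzaldehyde followed by formate methanolysis, as in step 2.

**Step 5**
Reactants: 9 5-bromo-1,2,3-trimethoxybenzene
Product: 10 6-bromo-2,3,4-trimethoxybenzaldehyde
Conditions: Cl2CHOMe (1.3 equiv), TiCl4 (2 equiv), CH2Cl2, −10 to 0 °C; then H2O
Reagents that add atoms: dichloromethyl methyl ether, COC(Cl)Cl; water, O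
Why: Rieche formylation, in which the two free ring positions of 9 are equivalent by symmetry and each is ortho and para to methoxy groups, so only one aldehyde can form.

**Step 6**
Reactants: 8 ABC phenol; 10 6-bromo-2,3,4-trimethoxybenzaldehyde
Product: 11 ABCD aldehyde (2,3,4-trimethoxybenzaldehyde bearing at C6 the aryloxy group of phenol 8)
Conditions: CuI (15 mol%), picolinic acid (30 mol%), K3PO4 (2 equiv), DMSO, 100 °C, argon
Reagents that add atoms: none
Why: Ullmann diaryl ether synthesis in which the ortho formyl group of 10 accelerates oxidative addition at the C–Br bond, whose other neighbour is only a hydrogen.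

**Step 7**
Reactants: 11 ABCD aldehyde
Product: 13 ABCD phenol (2,3,4-trimethoxyphenol bearing at C6 the aryloxy group of phenol 8), via ABCD formate 12 (not isolated)
Conditions: mCPBA (1.2 equiv), CH2Cl2, 0 °C to rt; aqueous NaHCO3 wash; then K2CO3 (cat.), MeOH, rt
Reagents that add atoms: mCPBA, OOC(=O)c1cccc(Cl)c1
Why: Baeyer–Villiger oxidation, favoured because the formyl-bearing carbon of ring D has oxygen substituents at both ortho positions and at the para position, followed by formate methanolysis.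

**Step 8**
Reactants: 13 ABCD phenol; 14 methyl but-2-ynoate
Product: 15 methyl (E)-3-(ABCD-aryloxy)but-2-enoate (aryloxy trans to the ester, methyl cis to it)
Conditions: Cs2CO3 (20 mol%), DMF, 60 °C
Reagents that add atoms: none
Why: Base-catalysed oxa-Michael addition of the phenoxide to the alkynoate, which should settle on the thermodynamically preferred (E) isomer because phenoxide addition is reversible at this temperature.

**Step 9**
Reactants: 16 2,6-dimethoxyphenol; 9 5-bromo-1,2,3-trimethoxybenzene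
Product: 17 5-(2,6-dimethoxyphenoxy)-1,2,3-trimethoxybenzene
Conditions: CuI (10 mol%), picolinic acid (20 mol%), K3PO4 (2 equiv), DMSO, 100 °C, argon
Reagents that add atoms: none
Why: Ullmann diaryl ether synthesis between an electron-rich, strongly nucleophilic di-ortho-substituted phenoxide and an aryl bromide with no ortho substituent.

**Step 10**
Reactants: 17 5-(2,6-dimethoxyphenoxy)-1,2,3-trimethoxybenzene
Product: 19 3,5-dimethoxy-4-(3,4,5-trimethoxyphenoxy)phenol (FG phenol), via FG pinacol boronate 18 (not isolated)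
Conditions: [Ir(OMe)(cod)]2 (1.5 mol%), 4,4'-di-tert-butyl-2,2'-bipyridine (3 mol%), B2pin2 (0.6 equiv), THF, 80 °C; then 30% aq. H2O2, NaOH, THF/H2O, 0 °C to rt
Reagents that add atoms: hydrogen peroxide, OO (bis(pinacolato)diboron, CC1(C)OB(OC1(C)C)B1OC(C)(C)C(C)(C)O1, supplies only the boryl group of 18)
Why: Sterically governed iridium-catalysed C–H borylation reaches only the one C–H bond without an ortho substituent (para to the ether oxygen of ring F), and alkaline peroxide oxidation of the arylboronate gives the phenol at that carbon.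

**Step 11**
Reactants: 19 FG phenol; 20 2-bromo-N-methoxy-N-methylacetamide
Product: 21 2-(FG-aryloxy)-N-methoxy-N-methylacetamide
Conditions: K2CO3 (1.5 equiv), acetone, reflux
Reagents that add atoms: none
Why: Williamson ether synthesis, an SN2 displacement by an unhindered phenoxide at a primary bromide activated by the adjacent amide carbonyl.

**Step 12**
Reactants: 15 methyl (E)-3-(ABCD-aryloxy)but-2-enoate; 21 2-(FG-aryloxy)-N-methoxy-N-methylacetamide
Product: 23 pentadeca-O-methyl heptamer, 5-(ABCD-aryloxy)-2-(FG-aryloxy)benzene-1,3-diol, via keto ester 22 (not isolated)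
Conditions: LiN(iPr)2 (1.1 equiv), THF, −78 °C; 21 (1.0 equiv), −78 to 0 °C; then LiN(SiMe3)2 (3 equiv), 0 to 50 °C; 1 M HCl, 0 °C
Reagents that add atoms: none
Why: LiN(iPr)2 removes a proton from the methyl group of 15, which lies cis to the coordinating ester, and the extended enolate attacks amide 21 through its terminal carbon to give a chelated tetrahedral adduct that cannot be acylated twice and collapses on warming to the lithium enolate of keto ester 22 (bond E5–E6). Under LiN(SiMe3)2 this enolate equilibrates by proton transfer with the regioisomeric enolate at the aryloxy-bearing carbon, which attacks the ester carbonyl (bond E3–E4), expels methoxide and tautomerises to the resorcinol dianion. The closest known reactions are the terminal acylation of lithiated 3-alkoxybut-2-enoates used for 4-alkoxy-2-pyranones and the Claisen closure of 5-oxohexanoates to cyclohexane-1,3-diones, as in dimedone and olivetol syntheses, where a ketone enolate likewise cyclises from beneath a more stable enolate. Ring E closes by 6-exo-trig attack of an enolate carbon on the ester, and no stereocentre is formed. The step needs carbon rather than oxygen attack on the ester and survival of the vinylogous aryl ester: lactonisation would have to expel lithium methoxide from a stabilised enolate and should be reversible, whereas carbon acylation is made irreversible by aromatisation and deprotonation, and the enolate character of the chain, the di-ortho-substituted ring D aryloxy group and the non-nucleophilic amide bases shield the β-carbon from addition–elimination. The (E) geometry of 15 places the acylated methyl group and the ester on the same side of the double bond, as ring closure requires.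

**Step 13**
Reactants: 23 pentadeca-O-methyl heptamer
Product: 24 CNP0304148.0 (heptadecahydroxy heptamer)
Conditions: BBr3 (30 equiv), CH2Cl2, −78 °C to rt, argon; H2O, 0 °C
Reagents that add atoms: none
Why: Lewis-acid cleavage of aryl methyl ethers, in which BBr3 coordinates each methoxy oxygen and bromide attacks the methyl carbon by SN2, while the diaryl ether C–O bonds, which offer no sp3 carbon, should remain intact.

**Compound list**

1 | 2,4,6-trimethoxyphenol | COc1cc(OC)c(O)c(OC)c1 | starting material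
2 | 4-bromo-2,6-dimethoxybenzaldehyde | COc1cc(Br)cc(OC)c1C=O | starting material
3 | AB aldehyde, 2,6-dimethoxy-4-(2,4,6-trimethoxyphenoxy)benzaldehyde | COc1cc(OC)c(Oc2cc(OC)c(C=O)c(OC)c2)c(OC)c1 | intermediate
4 | AB formate, 2,6-dimethoxy-4-(2,4,6-trimethoxyphenoxy)phenyl formate | COc1cc(OC)c(Oc2cc(OC)c(OC=O)c(OC)c2)c(OC)c1 | intermediate
5 | AB phenol, 2,6-dimethoxy-4-(2,4,6-trimethoxyphenoxy)phenol | COc1cc(OC)c(Oc2cc(OC)c(O)c(OC)c2)c(OC)c1 | intermediate
6 | ABC aldehyde, 4-[2,6-dimethoxy-4-(2,4,6-trimethoxyphenoxy)phenoxy]-2,6-dimethoxybenzaldehyde | COc1cc(OC)c(Oc2cc(OC)c(Oc3cc(OC)c(C=O)c(OC)c3)c(OC)c2)c(OC)c1 | intermediate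
7 | ABC formate, formate ester of phenol 8 | COc1cc(OC)c(Oc2cc(OC)c(Oc3cc(OC)c(OC=O)c(OC)c3)c(OC)c2)c(OC)c1 | intermediate
8 | ABC phenol, 4-[2,6-dimethoxy-4-(2,4,6-trimethoxyphenoxy)phenoxy]-2,6-dimethoxyphenol | COc1cc(OC)c(Oc2cc(OC)c(Oc3cc(OC)c(O)c(OC)c3)c(OC)c2)c(OC)c1 | intermediate
9 | 5-bromo-1,2,3-trimethoxybenzene | COc1cc(Br)cc(OC)c1OC | starting material
10 | 6-bromo-2,3,4-trimethoxybenzaldehyde | COc1cc(Br)c(C=O)c(OC)c1OC | intermediate
11 | ABCD aldehyde, 2,3,4-trimethoxy-6-(aryloxy of 8)benzaldehyde | COc1cc(OC)c(Oc2cc(OC)c(Oc3cc(OC)c(Oc4cc(OC)c(OC)c(OC)c4C=O)c(OC)c3)c(OC)c2)c(OC)c1 | intermediate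
12 | ABCD formate, formate ester of phenol 13 | COc1cc(OC)c(Oc2cc(OC)c(Oc3cc(OC)c(Oc4cc(OC)c(OC)c(OC)c4OC=O)c(OC)c3)c(OC)c2)c(OC)c1 | intermediate
13 | ABCD phenol, 2,3,4-trimethoxy-6-(aryloxy of 8)phenol | COc1cc(OC)c(Oc2cc(OC)c(Oc3cc(OC)c(Oc4cc(OC)c(OC)c(OC)c4O)c(OC)c3)c(OC)c2)c(OC)c1 | intermediate
14 | methyl but-2-ynoate | CC#CC(=O)OC | starting material
15 | methyl (E)-3-(ABCD-aryloxy)but-2-enoate | COc1cc(OC)c(Oc2cc(OC)c(Oc3cc(OC)c(Oc4cc(OC)c(OC)c(OC)c4O/C(C)=C/C(=O)OC)c(OC)c3)c(OC)c2)c(OC)c1 | intermediate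
16 | 2,6-dimethoxyphenol | COc1cccc(OC)c1O | starting material
17 | 5-(2,6-dimethoxyphenoxy)-1,2,3-trimethoxybenzene | COc1cccc(OC)c1Oc1cc(OC)c(OC)c(OC)c1 | intermediate
18 | FG pinacol boronate, 2-[3,5-dimethoxy-4-(3,4,5-trimethoxyphenoxy)phenyl]-4,4,5,5-tetramethyl-1,3,2-dioxaborolane | COc1cc(B2OC(C)(C)C(C)(C)O2)cc(OC)c1Oc1cc(OC)c(OC)c(OC)c1 | intermediate
19 | FG phenol, 3,5-dimethoxy-4-(3,4,5-trimethoxyphenoxy)phenol | COc1cc(O)cc(OC)c1Oc1cc(OC)c(OC)c(OC)c1 | intermediate
20 | 2-bromo-N-methoxy-N-methylacetamide | CON(C)C(=O)CBr | starting material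
21 | 2-(FG-aryloxy)-N-methoxy-N-methylacetamide | CON(C)C(=O)COc1cc(OC)c(Oc2cc(OC)c(OC)c(OC)c2)c(OC)c1 | intermediate
22 | keto ester, methyl (E)-3-(ABCD-aryloxy)-6-(FG-aryloxy)-5-oxohex-2-enoate | COc1cc(OC)c(Oc2cc(OC)c(Oc3cc(OC)c(Oc4cc(OC)c(OC)c(OC)c4O/C(CC(=O)COc4cc(OC)c(Oc5cc(OC)c(OC)c(OC)c5)c(OC)c4)=C/C(=O)OC)c(OC)c3)c(OC)c2)c(OC)c1 | intermediate
23 | pentadeca-O-methyl heptamer, 5-(ABCD-aryloxy)-2-(FG-aryloxy)benzene-1,3-diol | COc1cc(OC)c(Oc2cc(OC)c(Oc3cc(OC)c(Oc4cc(OC)c(OC)c(OC)c4Oc4cc(O)c(Oc5cc(OC)c(Oc6cc(OC)c(OC)c(OC)c6)c(OC)c5)c(O)c4)c(OC)c3)c(OC)c2)c(OC)c1 | intermediate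
24 | CNP0304148.0 | Oc1cc(O)c(Oc2cc(O)c(Oc3cc(O)c(Oc4cc(O)c(O)c(O)c4Oc4cc(O)c(Oc5cc(O)c(Oc6cc(O)c(O)c(O)c6)c(O)c5)c(O)c4)c(O)c3)c(O)c2)c(O)c1 | target

**Totals.** 13 steps in all; the longest linear sequence is 9 steps (1, 2, 3, 4, 6, 7, 8, 12, 13).

**Steps most likely to fail**

Step 12. The ketone enolate may close through oxygen (lactonisation to a 2-pyranone), the ring D aryloxide may be lost by addition–elimination, or proton transfer to the aryloxy-bearing carbon may be too slow for carbon–carbon closure. In that case the annulation is abandoned and ring E is introduced by the coupling/oxidation pair of steps 1–4. Setting out from 13, CuI/picolinic acid/K3PO4 coupling with 2 should give the ABCDE aldehyde F1. mCPBA should convert it into the ABCDE formate F2, and catalytic K2CO3 in methanol should release the ABCDE phenol F3. A second coupling with 2 should give the ABCDEF aldehyde F4, mCPBA the ABCDEF formate F5, and methanolysis the ABCDEF phenol F6. Coupling of F6 with 9 should give the heptadeca-O-methyl heptamer F7, and BBr3 should cleave all seventeen methyl ethers, so that the route is rejoined at 24.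

Step 6. The copper cycle may stall on this most crowded pairing (a large di-ortho-substituted phenoxide and an ortho-substituted bromide), leading to protodebromination of 10 and oxidative loss of the phenoxide. The fallback replaces copper catalysis by an uncatalysed SNAr reaction. Rieche formylation of commercial 5-fluoro-1,2,3-trimethoxybenzene should give 6-fluoro-2,3,4-trimethoxybenzaldehyde F8. Setting out from 8, its potassium phenoxide (K2CO3, DMF, 110 °C) should displace the fluoride ortho to the formyl group, and the route is rejoined at 11.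

Step 13. Cleavage of some of the fifteen ethers may be incomplete, and the pyrogallol-type rings may oxidise in air during isolation of the free polyphenol. The fallback carries the product through a stable, chromatographable derivative. Setting out from 23, the crude material from the BBr3 treatment is acetylated (Ac2O, pyridine) to the heptadeca-O-acetate F9. This is purified on silica, and under-demethylated fractions are returned to BBr3. Acid methanolysis under argon (HCl generated from AcCl in MeOH) then releases the phenols, and the route is rejoined at 24.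

**Further compounds**

F1 | step 12 | ABCDE aldehyde | COc1cc(OC)c(Oc2cc(OC)c(Oc3cc(OC)c(Oc4cc(OC)c(OC)c(OC)c4Oc4cc(OC)c(C=O)c(OC)c4)c(OC)c3)c(OC)c2)c(OC)c1
F2 | step 12 | ABCDE formate | COc1cc(OC)c(Oc2cc(OC)c(Oc3cc(OC)c(Oc4cc(OC)c(OC)c(OC)c4Oc4cc(OC)c(OC=O)c(OC)c4)c(OC)c3)c(OC)c2)c(OC)c1
F3 | step 12 | ABCDE phenol | COc1cc(OC)c(Oc2cc(OC)c(Oc3cc(OC)c(Oc4cc(OC)c(OC)c(OC)c4Oc4cc(OC)c(O)c(OC)c4)c(OC)c3)c(OC)c2)c(OC)c1
F4 | step 12 | ABCDEF aldehyde | COc1cc(OC)c(Oc2cc(OC)c(Oc3cc(OC)c(Oc4cc(OC)c(OC)c(OC)c4Oc4cc(OC)c(Oc5cc(OC)c(C=O)c(OC)c5)c(OC)c4)c(OC)c3)c(OC)c2)c(OC)c1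
F5 | step 12 | ABCDEF formate | COc1cc(OC)c(Oc2cc(OC)c(Oc3cc(OC)c(Oc4cc(OC)c(OC)c(OC)c4Oc4cc(OC)c(Oc5cc(OC)c(OC=O)c(OC)c5)c(OC)c4)c(OC)c3)c(OC)c2)c(OC)c1
F6 | step 12 | ABCDEF phenol | COc1cc(OC)c(Oc2cc(OC)c(Oc3cc(OC)c(Oc4cc(OC)c(OC)c(OC)c4Oc4cc(OC)c(Oc5cc(OC)c(O)c(OC)c5)c(OC)c4)c(OC)c3)c(OC)c2)c(OC)c1
F7 | step 12 | heptadeca-O-methyl heptamer | COc1cc(OC)c(Oc2cc(OC)c(Oc3cc(OC)c(Oc4cc(OC)c(OC)c(OC)c4Oc4cc(OC)c(Oc5cc(OC)c(Oc6cc(OC)c(OC)c(OC)c6)c(OC)c5)c(OC)c4)c(OC)c3)c(OC)c2)c(OC)c1
F8 | step 6 | 6-fluoro-2,3,4-trimethoxybenzaldehyde | COc1cc(F)c(C=O)c(OC)c1OC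
F9 | step 13 | heptadeca-O-acetate of 24 | CC(=O)Oc1cc(OC(C)=O)c(Oc2cc(OC(C)=O)c(Oc3cc(OC(C)=O)c(Oc4cc(OC(C)=O)c(OC(C)=O)c(OC(C)=O)c4Oc4cc(OC(C)=O)c(Oc5cc(OC(C)=O)c(Oc6cc(OC(C)=O)c(OC(C)=O)c(OC(C)=O)c6)c(OC(C)=O)c5)c(OC(C)=O)c4)c(OC(C)=O)c3)c(OC(C)=O)c2)c(OC(C)=O)c1
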